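(All runs come from a simulation for substances that don't exist.)

- In the violet run 55.5% of the substrate lies in neither product at 10.0 min, yet target reads 24.9% at 3.00 min and 25.1% at 10.0 min. So you should look for what stopped the flask somewhere other than substrate.

| flask | substrate | partner | protic impurity | free catalyst | remark | time |
|---|---|---|---|---|---|---|
| violet | 20 mM | 1 equiv | 10 mM | 0.61 mol% | run made earlier |  |
| red | 30 mM | 1 equiv | 10 mM | 0.61 mol% | run made earlier |  |
| dusk | 20 mM | 1.00 equiv | 10.0 mM | 0.61 mol% | a single well-mixed tank run continuously and read at steady state, 45.0 min in it on average |  |
| midnight | 20 mM (fed, over 15.0 min) | 1.00 equiv | 10.0 mM | 0.61 mol% | all but substrate at the start; substrate goes in evenly over 15.0 min, the run ends at 15 min | 15 min |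
| summer | 20 mM | 1.00 equiv | 10.0 mM | 0.61 mol% | a single well-mixed tank run continuously and read at steady state, 15 min in it on average |  |
| winter | 20 mM | 1.00 equiv | 10.0 mM | 0.61 mol% | a closed flask charged with all of it at once and left for 15 min | 15 min |

- violet (time / min: target / %, over-reaction product / %): 1.00: 17.5, 9.8; 3.00: 24.9, 18.2; 6.00: 24.6, 17.1; 10.0: 25.1, 19.4
- red (time / min: target / %, over-reaction product / %): 1.00: 18.3, 14.3; 2.50: 25.4, 22.8; 3.00: 25.5, 22.8; 5.00: 26.6, 23.9

(readings scatter by 0.5 percentage points)

- the stated concentrations are those of everything mixed, before any reaction; amounts are the same in each set-up
- the feed brings no volume worth counting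
- the earlier runs were made in a closed, stirred flask

- the set-up with the highest share of target in all that became target or over-reaction product, at the outlet or at the end ("none" if the first two lie within 2 percentage points) (dusk / midnight / summer / winter / none)
- share of target in all that became target or over-reaction product, at the outlet or at the end, dusk
- share of target in all that became target or over-reaction product, at the outlet or at the end, midnight
- share of target in all that became target or over-reaction product, at the outlet or at the end, summer
- share of target in all that became target or over-reaction product, at the outlet or at the end, winter

- Count the partner, taking one in each target and two in each over-reaction product. The partner gap of violet is 7.22 mM: the partner charged, less what target holds, less what over-reaction product holds. In the red run the same sum gives 7.68 mM.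
- You may object that the catalyst died and the gap is partner still waiting. But red carries 10.0 mM more partner, and its gap grew by 0.460 mM, so the products took the rest of that extra partner.
- Both gaps are smaller than the impurity charge of 10.0 mM. I therefore read partner as the limiting reagent, with the gap being what impurity took from it.
- Violet's gap stood by about 3.00 min, so impurity took partner at about 2.41 mM min⁻¹ on average over those minutes. That is faster than midnight's feed of 1.33 mM min⁻¹, so I expect midnight's gap to come close to 10.0 mM.
- That leaves midnight about 10.0 mM of partner for products, which means between 25.0% and 50.0% of its substrate converted.
- Won't the substrate excess shield target? Not if over-reaction is partner meeting target. Midnight's feed is slower than violet's first-minute formation of 5.46 mM min⁻¹, so in its first minutes midnight's partner has less substrate beside it than violet's had, and I expect more of its target to go on to over-reaction product. I put midnight below winter, which repeats violet's charge and so about its 56.4%.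
- The forecast reads the stall differently: “something dies on a fixed clock”. It names midnight as best, at 70% (55% to 84%), with winter at 57.7%, dusk at 49.5% and summer at 50%. My own choice is winter.

    partner + free catalyst ⇌ catalyst intermediate A (K = 100 M⁻¹, k = 190 M⁻¹ s⁻¹)
    substrate + catalyst intermediate A → catalyst intermediate B (k = 300 M⁻¹ s⁻¹)
    catalyst intermediate B ⇌ catalyst intermediate C (K = 0.770, k = 310 s⁻¹)
    catalyst intermediate C → free catalyst + target (k = 4.30 s⁻¹)
    partner + target → over-reaction product (k = 1.50 M⁻¹ s⁻¹)
    partner + protic impurity → quenched reagent (k = 1.30 M⁻¹ s⁻¹)

Winter comes first at 57.3%, then dusk at 48.5%, summer at 48.4% and midnight at 43.5%, which is 27 percentage points below the forecast. Midnight ends with 67.3% of its substrate unconverted and 14.2% as target. That target and share put over-reaction product at 18.5%, so midnight's partner gap is 9.77 mM, against 10.0 mM of impurity. Winter, with 25.4% as target, has a partner gap of 7.35 mM.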